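The numbers in the tables stem from a simulated flask on assumed constants; the scatter is artificial.

A small charge of impurity, 79 µM, stands against 0.47 mM of initiator in both alpha and beta, and we must choose which recipe ends with the longer chains.

| setting | teal | ochre | amber | alpha | beta |
|---|---|---|---|---|---|
| free monomer | 0.047 M (fed, over 1.0 h) | 0.047 M (fed, over 1.0 h) | 0.047 M (fed, over 1.0 h) | 0.047 M (fed, over 1.0 h) | 0.047 M (fed, over 3.0 h) |
| initiator | 0.23 mM | 0.35 mM | 0.47 mM | 0.47 mM | 0.47 mM |
| impurity | 79 µM | 79 µM | 120 µM | 79 µM | 79 µM |
| remark | run made earlier | run made earlier | run made earlier |  |  |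
| time |  |  |  | 3.0 h | 3.0 h |

| run | time / h | monomer in chains / % | free monomer / % |
|---|---|---|---|
| teal | 0.417 | 0.5 | 41.6 |
| teal | 0.833 | 0.2 | 85.1 |
| teal | 1.33 | 2.7 | 98.0 |
| teal | 1.50 | 2.8 | 96.6 |
| teal | 2.00 | 7.2 | 93.4 |
| teal | 2.50 | 12.5 | 89.0 |
| teal | 3.00 | 15.9 | 85.6 |
| ochre | 0.417 | 0.6 | 42.3 |
| ochre | 0.833 | 1.6 | 82.7 |
| ochre | 1.33 | 4.4 | 93.6 |
| ochre | 1.50 | 6.1 | 93.8 |
| ochre | 2.00 | 12.1 | 86.8 |
| ochre | 2.50 | 16.2 | 81.4 |
| ochre | 3.00 | 25.4 | 76.7 |
| amber | 0.250 | 0 | 24.4 |
| amber | 0.833 | 1.9 | 82.5 |
| amber | 1.33 | 6.8 | 93.4 |
| amber | 2.00 | 14.6 | 83.7 |
| amber | 3.00 | 28.5 | 70.0 |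

(readings scatter by 1 percentage point)

- the average divides the monomer in chains by the number of chains begun, living and dead together
- the earlier runs do not show the number of chains; that part of a forecast is a guess
- percentages count the whole charge, also what has not yet gone in

- which of the two ends with the longer chains by the average number of monomer units in a chain (chains begun, living or dead) ("neither" if they lie within 10%) (alpha / beta / neither)
- average number of monomer units in a chain (chains begun, living or dead) at the end, alpha
- average number of monomer units in a chain (chains begun, living or dead) at the end, beta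

Chain length here is the number-average length: monomer in chains over chains begun. We count the impurity as taking its own amount of initiator, which leaves 0.391 mM of usable initiator. Chains begun then stand at or below that amount. The charge divided by usable initiator gives 120, the floor scale: the length at full conversion if usable initiator had begun a chain throughout. A flask's floor length is its share of monomer in chains times this scale, and its true average lies at or above that.

Amber read 28.5% in chains at 3.00 h with less usable initiator, so we take that reading as a low share for alpha. This gives alpha a floor near 34.3. A fed portion of free monomer spends on average 2.50 h in alpha and 1.50 h in beta. Alpha's free monomer is exposed longer, so we scale alpha's figure by exposure to about 20.6 for beta and expect alpha to end longer. That scaled figure for beta is a rough estimate, not a bound, and neither figure is an estimate of the length.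

The forecast gave alpha, with 36 for alpha and 23 for beta. On chains it said: “Chains begun are a guess, between 0.39 and 0.47 mM, and I take about 0.43 mM.”

The flask gives alpha, with 54.4 for alpha and 32.5 for beta.

    free monomer + initiator → living end + monomer in chains (k = 0.234 /M/min)
    free monomer + living end → monomer in chains + living end, rate k2*[living end]*[free monomer] (k = 13.8 /M/min)
    initiator + impurity → spent initiator A (k = 14200 /M/min)
    initiator + monomer in chains → spent initiator B (k = 0.420 /M/min)

Alpha's 32.4% in chains gives a floor of 38.9 on the scale, and its average stands at 54.4, with living end at 2.80 × 10⁻⁴ M against the usable 0.391 mM. In beta at 2.42 h, growth on living ends used free monomer 52 times as fast as the beginning of new chains, and 29% of beta's initiator was still there at the end. The flask like beta with 0.019 M of free monomer has a floor of 4.14 and reads 13.1.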